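We choose to count nucleophile in pairs. Electrophile couples reversibly with nucleophile to product and acid set free, and nucleophile binds that acid, at balance, as protonated nucleophile. Beside this, electrophile meets protic impurity to give quenched substrate, and two electrophile give homo dimer.

electrophile 0.27 M; nucleophile 0.405 M; protic impurity 0.0135 M; time 30 h

1. part of the electrophile that has reacted at 30 h
2. share of the unused nucleophile that is free and not bound as protonated nucleophile, at 30 h

- in percentages every species weighs as the electrophile in it: one homo dimer counts as two
- for a step with 2 of a species take k times the square, and two of it per event
- run time (flask): 30 h

    electrophile + protic impurity → quenched substrate (k1 = 2.81 /M/h)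
    electrophile + nucleophile ⇌ acid set free + product (K2 = 0.833, k2 = 2.72 /M/h)
    2 electrophile → homo dimer (k3 = 0.177 /M/h)
    nucleophile + acid set free ⇌ protonated nucleophile, settled at all times (K4 = 10900 /M)

In the first instants coupling is the fast step. By its forward rate alone, electrophile has a half-life of 0.63 h, shorter than the 18 h of the impurity step, and just after the start that forward rate uses electrophile 12 times as fast as dimerisation. The binding constant times the starting nucleophile is 4400, so at the start nearly all acid set free sits on a second nucleophile. Each coupling thus costs two nucleophile. Our quantity is the paired share, the nucleophile charge over the electrophile charge, divided by two: 75.0%. It lies below the whole charge, so nucleophile is the limiting reagent.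

In the middle, we let product climb towards the paired share, and we allow the impurity its whole charge, 5.00% of the electrophile. We assume the rest, 20.0%, goes on by dimerisation alone. Second-order decay over the run leaves 12.7%, so we reckon 87.3% reacted.

At the end we take coupling and acid binding as balanced, since the coupling half-life is short against the run. With product and bound nucleophile both put at the paired share, free nucleophile is 4.25% of the electrophile charge, which gives 5.36%.

The forecast says 89.5% and 6%, on the ground that “Each coupling event uses two nucleophiles because the strongly bound acid takes a second one”. Our two figures stand a little lower.

The flask gives 89.5% and 5.79%. After 30.0 h product stands at 73.0% of the charge, 2 percentage points under the paired share of 75.0%.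

In the neighbour flask with 0.10 M of nucleophile, the paired share is 18.5%. That flask computes to 18.6% product after 30.0 h.

Its constants were drawn at random within sensible limits; the rest is arithmetic.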